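**Retrosynthetic overview**

1. Core numbering: C1 (C=O), C2 (N-bearing), C3 (=CH), C4 (C–OH), C5 and C6 (epoxide, C6 next to C1). Last disconnections: Stille union of a C4 (E)-vinylstannane with the iododienamide of the aminohydroxycyclopentenone unit, and copper-catalysed N-vinylation of the upper trienamide at a C2–Br bond.
2. The epoxycyclohexenone carbocycle is made by one-carbon ring expansion: dibromocarbene is inserted between C1 and C3 of an enantiopure epoxycyclopentanone (ring atoms C1, C3, C4, C5, C6), used as its silyl enol ether. The inserted carbon is C2 and arrives carrying bromine.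
3. Enabling feature: in the ring C1(=O)–C2(N)=C3–C4(OH)–C5–C6(epoxide), the ketone C1 is flanked by a heteroatom-bearing sp2 carbon C2, which is the retron of an enol ether/dihalocarbene expansion to a 2-halo enone. C6 is an epoxide carbon that cannot enolise, so the five-membered ketone can form only the C1=C3 enol ether.
4. All three stereocentres are set on the five-membered ring: acetylide addition anti to the silyloxy group of (R)-4-silyloxycyclopentenone (C4), then epoxidation directed by two cis hydroxyls (C5, C6 syn to the C4–OH).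
5. Ring order: cyclopentene (purchased), fused epoxide (step 3), six-membered carbocycle (step 6). The hydroxycyclopentenone ring comes from cyclopentane-1,3-dione.

Key step: step 6

Remark: compounds 1, 2, 11, 12, 20 and 23 are taken to be purchasable, and the aminocyclopentenone unit is drawn as its enol tautomer throughout.

**Route**

Step 1
Reactants: 1 (4R)-4-[(tert-butyldimethylsilyl)oxy]cyclopent-2-en-1-one; 2 (triethylsilyl)acetylene
Product: 4 (1S,4R)-4-[(tert-butyldimethylsilyl)oxy]-1-[(triethylsilyl)ethynyl]cyclopent-2-en-1-ol, via lithium (triethylsilyl)acetylide 3 (not isolated)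
Conditions: 2, n-BuLi, THF, −78 °C; then 1, −78 °C; H2O quench
Reagents that add atoms: none
Why: 1,2-Addition of a lithium acetylide to the enone carbonyl; attack anti to the silyloxy group should set the tertiary carbinol as (S) with OH cis to OTBS, and any minor epimer would be removed by chromatography so that the enantiopurity of 1 passes into C4 of the target.

Step 2
Reactants: 4 (1S,4R)-4-[(tert-butyldimethylsilyl)oxy]-1-[(triethylsilyl)ethynyl]cyclopent-2-en-1-ol
Product: 5 (1S,4R)-1-[(triethylsilyl)ethynyl]cyclopent-2-ene-1,4-diol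
Conditions: HF·pyridine, pyridine/THF, 0 °C to rt
Reagents that add atoms: none
Why: Fluoride-mediated cleavage of the secondary silyl ether; the C(sp)–SiEt3 bond and the tertiary alcohol are stable to buffered HF and no stereocentre is touched.

Step 3
Reactants: 5 (1S,4R)-1-[(triethylsilyl)ethynyl]cyclopent-2-ene-1,4-diol
Product: 6 (1R,2R,4R,5R)-2-[(triethylsilyl)ethynyl]-6-oxabicyclo[3.1.0]hexane-2,4-diol
Conditions: VO(acac)2 (cat.), t-BuOOH (decane), CH2Cl2, 0 °C to rt
Reagents that add atoms: tert-butyl hydroperoxide CC(C)(C)OO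
Why: Vanadium-catalysed hydroxyl-directed epoxidation of an allylic alcohol; both allylic hydroxyls lie on the same ring face and deliver the oxidant there, so the epoxide should form cis to the tertiary OH, which sets the two epoxide stereocentres (future C5 and C6).

Step 4
Reactants: 6 (1R,2R,4R,5R)-2-[(triethylsilyl)ethynyl]-6-oxabicyclo[3.1.0]hexane-2,4-diol
Product: 7 (1S,4R,5R)-4-hydroxy-4-[(triethylsilyl)ethynyl]-6-oxabicyclo[3.1.0]hexan-2-one
Conditions: Dess–Martin periodinane, CH2Cl2, rt
Reagents that add atoms: none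
Why: Dess–Martin oxidation of the secondary alcohol; the tertiary alcohol cannot be oxidised and the α-stereocentre is an epoxide carbon that cannot epimerise by enolisation.

Step 5
Reactants: 7 (1S,4R,5R)-4-hydroxy-4-[(triethylsilyl)ethynyl]-6-oxabicyclo[3.1.0]hexan-2-one
Product: 8 (1S,4R,5R)-2,4-bis[(triethylsilyl)oxy]-4-[(triethylsilyl)ethynyl]-6-oxabicyclo[3.1.0]hex-2-ene
Conditions: Et3SiOTf, Et3N, CH2Cl2, −78 to 0 °C
Reagents that add atoms: triethylsilyl trifluoromethanesulfonate CC[Si](CC)(CC)OS(=O)(=O)C(F)(F)F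
Why: Soft enolisation with a silyl triflate and amine base forms the silyl enol ether and silylates the tertiary alcohol in the same operation; enolisation can go only toward the CH2 group because the other α-carbon is an epoxide carbon.

Step 6
Reactants: 8 (1S,4R,5R)-2,4-bis[(triethylsilyl)oxy]-4-[(triethylsilyl)ethynyl]-6-oxabicyclo[3.1.0]hex-2-ene
Product: 10 (1S,5R,6R)-3-bromo-5-[(triethylsilyl)oxy]-5-[(triethylsilyl)ethynyl]-7-oxabicyclo[4.1.0]hept-3-en-2-one, via dibromocyclopropane adduct 9 (not isolated)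
Conditions: CHBr3, KOtBu, pentane, −30 °C to rt
Reagents that add atoms: bromoform BrC(Br)Br
Why: Dibromocarbene adds to the electron-rich silyl enol ether C=C of 8 to give the 1-siloxy-6,6-dibromobicyclo[3.1.0]hexane 9, which should ionise its endo C–Br bond with siloxy assistance and open by disrotatory two-electron electrocyclic cyclopropyl-to-allyl cation ring opening (Woodward–Hoffmann–DePuy rule), then lose Et3SiBr to give the 2-bromo enone; the closest known reaction type is the ring expansion of cyclic silyl enol ethers with dihalocarbenes to 2-halocycloalk-2-enones, five-to-six enlargements included. The six-membered ring is not closed by a cyclisation but arises by cleavage of the internal C1–C3 bond of the fused cyclopropane, so that the inserted carbon becomes C2 between the former carbonyl carbon C1 and the former α-methylene C3. No new stereocentre is formed: C4, C5 and C6 are carried over unchanged, and the face of carbene attack is irrelevant because both cyclopropane ring-fusion carbons become sp2 and a gem-dibromide always offers the endo bromide needed for opening. The step needs regioselectivity (insertion between C1 and C3, not C1 and C6) and chemoselectivity (enol ether over alkyne and epoxide); the first is secured because the epoxide carbon C6 cannot be enolised, the second because the silyl enol ether is by far the most nucleophilic π-bond while the alkyne is shielded and deactivated by its SiEt3 group.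

Step 7
Reactants: 11 (2E)-4-methylpent-2-enal; 12 triethyl (2E)-4-phosphonobut-2-enoate
Product: 13 ethyl (2E,4E,6E)-8-methylnona-2,4,6-trienoate
Conditions: LiOH·H2O, 4 Å MS, THF, reflux
Reagents that add atoms: none
Why: Vinylogous Horner–Wadsworth–Emmons olefination with a stabilised phosphonate, which should give the new double bond as E while the two existing E double bonds are retained.

Step 8
Reactants: 13 ethyl (2E,4E,6E)-8-methylnona-2,4,6-trienoate
Product: 14 (2E,4E,6E)-8-methylnona-2,4,6-trienoic acid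
Conditions: LiOH, THF/MeOH/H2O, rt; then 1 M HCl
Reagents that add atoms: none
Why: Ester saponification under mild conditions that leave the conjugated triene geometry untouched.

Step 9
Reactants: 14 (2E,4E,6E)-8-methylnona-2,4,6-trienoic acid
Product: 16 (2E,4E,6E)-8-methylnona-2,4,6-trienamide, via acyl imidazole 15 (not isolated)
Conditions: CDI, THF, rt; then 28% aq NH3, 0 °C to rt
Reagents that add atoms: ammonia N
Why: Carboxyl activation as the acyl imidazole followed by ammonolysis gives the primary amide without conjugate addition to the triene.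

Step 10
Reactants: 10 (1S,5R,6R)-3-bromo-5-[(triethylsilyl)oxy]-5-[(triethylsilyl)ethynyl]-7-oxabicyclo[4.1.0]hept-3-en-2-one; 16 (2E,4E,6E)-8-methylnona-2,4,6-trienamide
Product: 17 (2E,4E,6E)-8-methyl-N-[(1S,5R,6R)-2-oxo-5-[(triethylsilyl)ethynyl]-5-[(triethylsilyl)oxy]-7-oxabicyclo[4.1.0]hept-3-en-3-yl]nona-2,4,6-trienamide
Conditions: CuI (cat.), N,N′-dimethylethylenediamine (cat.), K2CO3, toluene, 70 °C
Reagents that add atoms: none
Why: Goldberg-type copper-catalysed N-vinylation of a primary amide with a vinyl bromide; the C–Br bond of the 2-bromo enone is activated, substitution is at the bromine-bearing carbon so the enamide double bond stays at C2=C3, and the weak carbonate base in toluene should spare the epoxide and both silyl groups.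

Step 11
Reactants: 17 (2E,4E,6E)-8-methyl-N-[(1S,5R,6R)-2-oxo-5-[(triethylsilyl)ethynyl]-5-[(triethylsilyl)oxy]-7-oxabicyclo[4.1.0]hept-3-en-3-yl]nona-2,4,6-trienamide
Product: 18 (2E,4E,6E)-N-[(1S,5R,6R)-5-ethynyl-5-hydroxy-2-oxo-7-oxabicyclo[4.1.0]hept-3-en-3-yl]-8-methylnona-2,4,6-trienamide
Conditions: TBAF, AcOH, THF, 0 °C to rt
Reagents that add atoms: none
Why: Fluoride-induced cleavage of the O–Si and C(sp)–Si bonds, buffered with acetic acid so that the base-sensitive epoxy enone is not exposed to free alkoxide or acetylide.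

Step 12
Reactants: 18 (2E,4E,6E)-N-[(1S,5R,6R)-5-ethynyl-5-hydroxy-2-oxo-7-oxabicyclo[4.1.0]hept-3-en-3-yl]-8-methylnona-2,4,6-trienamide
Product: 19 (2E,4E,6E)-N-[(1S,5R,6R)-5-hydroxy-2-oxo-5-[(E)-2-(tributylstannyl)ethenyl]-7-oxabicyclo[4.1.0]hept-3-en-3-yl]-8-methylnona-2,4,6-trienamide
Conditions: Bu3SnH, PdCl2(PPh3)2 (cat.), THF, 0 °C
Reagents that add atoms: tributyltin hydride CCCC[SnH](CCCC)CCCC
Why: Palladium-catalysed syn-hydrostannylation of a terminal alkyne; the bulky tertiary carbinol should steer tin to the terminal carbon and give the (E)-vinylstannane, and the alkyne should react much faster than the enone or the epoxy ketone.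

Step 13
Reactants: 20 ethyl (2E)-4-oxobut-2-enoate
Product: 21 ethyl (2E,4E)-5-iodopenta-2,4-dienoate
Conditions: CHI3, CrCl2, THF, 0 °C
Reagents that add atoms: iodoform IC(I)I
Why: Takai olefination of the aldehyde with the gem-dichromium species from iodoform and divalent chromium, which should give the (E)-vinyl iodide and leave the enoate untouched.

Step 14
Reactants: 21 ethyl (2E,4E)-5-iodopenta-2,4-dienoate
Product: 22 (2E,4E)-5-iodopenta-2,4-dienoic acid
Conditions: LiOH, THF/H2O, 0 °C to rt; then 1 M HCl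
Reagents that add atoms: none
Why: Ester saponification; the vinyl iodide is inert to cold aqueous hydroxide.

Step 15
Reactants: 23 cyclopentane-1,3-dione
Product: 24 2-(hydroxyimino)cyclopentane-1,3-dione
Conditions: NaNO2, aq HCl, 0 °C
Reagents that add atoms: sodium nitrite [Na+].[O-]N=O
Why: C-Nitrosation of the doubly activated methylene of a 1,3-dione, which tautomerises to the oxime.

Step 16
Reactants: 24 2-(hydroxyimino)cyclopentane-1,3-dione
Product: 25 2-amino-3-hydroxycyclopent-2-en-1-one hydrochloride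
Conditions: H2 (1 atm), Pd/C, HCl, MeOH, rt
Reagents that add atoms: hydrogen chloride Cl
Why: Catalytic hydrogenation of the oxime to the primary amine, trapped as the hydrochloride of the enolised amino dione so that self-condensation is avoided.

Step 17
Reactants: 22 (2E,4E)-5-iodopenta-2,4-dienoic acid; 25 2-amino-3-hydroxycyclopent-2-en-1-one hydrochloride
Product: 27 (2E,4E)-N-(2-hydroxy-5-oxocyclopent-1-en-1-yl)-5-iodopenta-2,4-dienamide, via (2E,4E)-5-iodopenta-2,4-dienoyl chloride 26 (not isolated)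
Conditions: (COCl)2, DMF (cat.), CH2Cl2, 0 °C, then evaporation; then 25, Et3N, THF, 0 °C to rt
Reagents that add atoms: none
Why: Acid chloride formation and N-acylation of the liberated amine; any O-acylated enol isomer should rearrange to the amide by O-to-N acyl shift.

Step 18
Reactants: 19 (2E,4E,6E)-N-[(1S,5R,6R)-5-hydroxy-2-oxo-5-[(E)-2-(tributylstannyl)ethenyl]-7-oxabicyclo[4.1.0]hept-3-en-3-yl]-8-methylnona-2,4,6-trienamide; 27 (2E,4E)-N-(2-hydroxy-5-oxocyclopent-1-en-1-yl)-5-iodopenta-2,4-dienamide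
Product: 28 Manumycin G, (2E,4E,6E)-N-[(1S,5S,6R)-5-hydroxy-5-[(1E,3E,5E)-7-[(2-hydroxy-5-oxocyclopent-1-en-1-yl)amino]-7-oxohepta-1,3,5-trien-1-yl]-2-oxo-7-oxabicyclo[4.1.0]hept-3-en-3-yl]-8-methylnona-2,4,6-trienamide
Conditions: PdCl2(MeCN)2 (cat.), DMF, rt, dark
Reagents that add atoms: none
Why: Stille coupling of a vinylstannane with a vinyl iodide under ligand-free conditions at room temperature, with retention of both alkene geometries so that the E,E,E-triene results; the free tertiary alcohol, the epoxy enone and the acidic enol should tolerate these neutral conditions.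

**Compound list**

1 | (4R)-4-[(tert-butyldimethylsilyl)oxy]cyclopent-2-en-1-one | O=C1C=C[C@H](O[Si](C)(C)C(C)(C)C)C1 | starting material
2 | (triethylsilyl)acetylene | C#C[Si](CC)(CC)CC | starting material
3 | lithium (triethylsilyl)acetylide | [Li]C#C[Si](CC)(CC)CC | intermediate
4 | (1S,4R)-4-[(tert-butyldimethylsilyl)oxy]-1-[(triethylsilyl)ethynyl]cyclopent-2-en-1-ol | C1[C@@](O)(C#C[Si](CC)(CC)CC)C=C[C@@H]1O[Si](C)(C)C(C)(C)C | intermediate
5 | (1S,4R)-1-[(triethylsilyl)ethynyl]cyclopent-2-ene-1,4-diol | C1[C@@](O)(C#C[Si](CC)(CC)CC)C=C[C@@H]1O | intermediate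
6 | (1R,2R,4R,5R)-2-[(triethylsilyl)ethynyl]-6-oxabicyclo[3.1.0]hexane-2,4-diol | C1[C@@](O)(C#C[Si](CC)(CC)CC)[C@@H]2O[C@@H]2[C@@H]1O | intermediate
7 | (1S,4R,5R)-4-hydroxy-4-[(triethylsilyl)ethynyl]-6-oxabicyclo[3.1.0]hexan-2-one | C1[C@@](O)(C#C[Si](CC)(CC)CC)[C@@H]2O[C@@H]2C1=O | intermediate
8 | (1S,4R,5R)-2,4-bis[(triethylsilyl)oxy]-4-[(triethylsilyl)ethynyl]-6-oxabicyclo[3.1.0]hex-2-ene | CC[Si](CC)(CC)OC1=C[C@@](O[Si](CC)(CC)CC)(C#C[Si](CC)(CC)CC)[C@@H]2O[C@H]12 | intermediate
9 | 7,7-dibromo-1,5-bis[(triethylsilyl)oxy]-5-[(triethylsilyl)ethynyl]-3-oxatricyclo[4.1.0.0^{2,4}]heptane (dibromocyclopropane adduct, cyclopropane anti to the epoxide) | [C@H]12[C@@](O[Si](CC)(CC)CC)(C#C[Si](CC)(CC)CC)[C@@H]3O[C@@H]3[C@@]1(O[Si](CC)(CC)CC)C2(Br)Br | intermediate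
10 | (1S,5R,6R)-3-bromo-5-[(triethylsilyl)oxy]-5-[(triethylsilyl)ethynyl]-7-oxabicyclo[4.1.0]hept-3-en-2-one | BrC1=C[C@@](O[Si](CC)(CC)CC)(C#C[Si](CC)(CC)CC)[C@@H]2O[C@@H]2C1=O | intermediate
11 | (2E)-4-methylpent-2-enal | CC(C)/C=C/C=O | starting material
12 | triethyl (2E)-4-phosphonobut-2-enoate | CCOC(=O)/C=C/CP(=O)(OCC)OCC | starting material
13 | ethyl (2E,4E,6E)-8-methylnona-2,4,6-trienoate | CC(C)/C=C/C=C/C=C/C(=O)OCC | intermediate
14 | (2E,4E,6E)-8-methylnona-2,4,6-trienoic acid | CC(C)/C=C/C=C/C=C/C(=O)O | intermediate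
15 | (2E,4E,6E)-1-(1H-imidazol-1-yl)-8-methylnona-2,4,6-trien-1-one (acyl imidazole) | CC(C)/C=C/C=C/C=C/C(=O)n1ccnc1 | intermediate
16 | (2E,4E,6E)-8-methylnona-2,4,6-trienamide | CC(C)/C=C/C=C/C=C/C(N)=O | intermediate
17 | (2E,4E,6E)-8-methyl-N-[(1S,5R,6R)-2-oxo-5-[(triethylsilyl)ethynyl]-5-[(triethylsilyl)oxy]-7-oxabicyclo[4.1.0]hept-3-en-3-yl]nona-2,4,6-trienamide | CC(C)/C=C/C=C/C=C/C(=O)NC1=C[C@@](O[Si](CC)(CC)CC)(C#C[Si](CC)(CC)CC)[C@@H]2O[C@@H]2C1=O | intermediate
18 | (2E,4E,6E)-N-[(1S,5R,6R)-5-ethynyl-5-hydroxy-2-oxo-7-oxabicyclo[4.1.0]hept-3-en-3-yl]-8-methylnona-2,4,6-trienamide | CC(C)/C=C/C=C/C=C/C(=O)NC1=C[C@@](O)(C#C)[C@@H]2O[C@@H]2C1=O | intermediate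
19 | (2E,4E,6E)-N-[(1S,5R,6R)-5-hydroxy-2-oxo-5-[(E)-2-(tributylstannyl)ethenyl]-7-oxabicyclo[4.1.0]hept-3-en-3-yl]-8-methylnona-2,4,6-trienamide | CC(C)/C=C/C=C/C=C/C(=O)NC1=C[C@@](O)(/C=C/[Sn](CCCC)(CCCC)CCCC)[C@@H]2O[C@@H]2C1=O | intermediate
20 | ethyl (2E)-4-oxobut-2-enoate | CCOC(=O)/C=C/C=O | starting material
21 | ethyl (2E,4E)-5-iodopenta-2,4-dienoate | CCOC(=O)/C=C/C=C/I | intermediate
22 | (2E,4E)-5-iodopenta-2,4-dienoic acid | OC(=O)/C=C/C=C/I | intermediate
23 | cyclopentane-1,3-dione | O=C1CCC(=O)C1 | starting material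
24 | 2-(hydroxyimino)cyclopentane-1,3-dione | O=C1CCC(=O)C1=NO | intermediate
25 | 2-amino-3-hydroxycyclopent-2-en-1-one hydrochloride | NC1=C(O)CCC1=O.Cl | intermediate
26 | (2E,4E)-5-iodopenta-2,4-dienoyl chloride | ClC(=O)/C=C/C=C/I | intermediate
27 | (2E,4E)-N-(2-hydroxy-5-oxocyclopent-1-en-1-yl)-5-iodopenta-2,4-dienamide | O=C(/C=C/C=C/I)NC1=C(O)CCC1=O | intermediate
28 | Manumycin G | CC(C)/C=C/C=C/C=C/C(=O)NC1=C[C@@](O)(/C=C/C=C/C=C/C(=O)NC2=C(O)CCC2=O)[C@@H]2O[C@@H]2C1=O | target

**Step count**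

Total steps: 18. Longest linear sequence: 10 steps (steps 1–6, 10, 11, 12, 18).

**Steps most likely to fail**

Step 6. The vinyl epoxide of 8 may open under the alkoxide base or traces of acid before the carbene is captured, or the dibromocyclopropane may ionise sluggishly. The fallback inserts the carbon stepwise, without free carbene or alkoxide. Setting out from 8, Furukawa cyclopropanation (Et2Zn, CH2I2, CH2Cl2, 0 °C) would give the tricyclic siloxycyclopropane F1. FeCl3 in DMF (Ito–Saegusa oxidative opening of the internal cyclopropane bond) would give the ring-expanded β-chloro ketone F2, and NaOAc in MeOH would eliminate HCl to the epoxy enone F3. Bromine addition followed by Et3N-induced dehydrobromination (CH2Cl2, 0 °C) would then return to 10.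

Step 10. The carbonate base and heating may degrade the α,β-epoxy ketone, or conjugate addition of the amidate may outrun C–N coupling at the hindered bromo enone. The fallback brings in nitrogen first and the acyl group second. Setting out from 10, Buchwald–Hartwig coupling with benzophenone imine (Pd2(dba)3, BINAP, Cs2CO3, toluene, 60 °C) would give the N-diphenylmethylidene amino enone F4. Aqueous citric acid in THF would release the primary 3-amino enone F5. N-Acylation with (2E,4E,6E)-8-methylnona-2,4,6-trienoyl chloride F6 (from acid 14 and oxalyl chloride) and LiOtBu in THF at −78 °C would return to 17.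

Step 12. Tin hydride may reduce the enone or the epoxy ketone under palladium catalysis, or tin may be delivered to the internal alkyne carbon. The fallback forms the C–C bond first and then turns the alkyne into the (E)-alkene. Setting out from 18, Sonogashira coupling with iodide 27 (PdCl2(PPh3)2, CuI, i-Pr2NH, THF, rt) would give the dienyne F7. Trans-hydrosilylation with BnMe2SiH catalysed by [Cp*Ru(MeCN)3]PF6 (acetone, 0 °C) would give the (Z)-vinylsilane F8; either silyl regioisomer leads to the same alkene. Protodesilylation (TBAF, CuI, THF, 0 °C) would replace silicon by hydrogen with retention and so arrive at 28.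

**Further compounds**

F1 | step 6 | 1,5-bis[(triethylsilyl)oxy]-5-[(triethylsilyl)ethynyl]-3-oxatricyclo[4.1.0.0^{2,4}]heptane (cyclopropane anti to the epoxide) | [C@H]12[C@@](O[Si](CC)(CC)CC)(C#C[Si](CC)(CC)CC)[C@@H]3O[C@@H]3[C@@]1(O[Si](CC)(CC)CC)C2
F2 | step 6 | (1S,5R,6R)-4-chloro-5-[(triethylsilyl)oxy]-5-[(triethylsilyl)ethynyl]-7-oxabicyclo[4.1.0]heptan-2-one (both C4 epimers) | C1(Cl)[C@@](O[Si](CC)(CC)CC)(C#C[Si](CC)(CC)CC)[C@@H]2O[C@@H]2C(=O)C1
F3 | step 6 | (1S,5R,6R)-5-[(triethylsilyl)oxy]-5-[(triethylsilyl)ethynyl]-7-oxabicyclo[4.1.0]hept-3-en-2-one | C1=C[C@@](O[Si](CC)(CC)CC)(C#C[Si](CC)(CC)CC)[C@@H]2O[C@@H]2C1=O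
F4 | step 10 | (1S,5R,6R)-3-[(diphenylmethylidene)amino]-5-[(triethylsilyl)oxy]-5-[(triethylsilyl)ethynyl]-7-oxabicyclo[4.1.0]hept-3-en-2-one | c1ccccc1C(c1ccccc1)=NC1=C[C@@](O[Si](CC)(CC)CC)(C#C[Si](CC)(CC)CC)[C@@H]2O[C@@H]2C1=O
F5 | step 10 | (1S,5R,6R)-3-amino-5-[(triethylsilyl)oxy]-5-[(triethylsilyl)ethynyl]-7-oxabicyclo[4.1.0]hept-3-en-2-one | NC1=C[C@@](O[Si](CC)(CC)CC)(C#C[Si](CC)(CC)CC)[C@@H]2O[C@@H]2C1=O
F6 | step 10 | (2E,4E,6E)-8-methylnona-2,4,6-trienoyl chloride | CC(C)/C=C/C=C/C=C/C(Cl)=O
F7 | step 12 | (2E,4E,6E)-N-[(1S,5R,6R)-5-hydroxy-5-[(3E,5E)-7-[(2-hydroxy-5-oxocyclopent-1-en-1-yl)amino]-7-oxohepta-3,5-dien-1-yn-1-yl]-2-oxo-7-oxabicyclo[4.1.0]hept-3-en-3-yl]-8-methylnona-2,4,6-trienamide | CC(C)/C=C/C=C/C=C/C(=O)NC1=C[C@@](O)(C#C/C=C/C=C/C(=O)NC2=C(O)CCC2=O)[C@@H]2O[C@@H]2C1=O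
F8 | step 12 | (2E,4E,6E)-N-[(1S,5R,6R)-5-[(1Z,3E,5E)-2-[benzyl(dimethyl)silyl]-7-[(2-hydroxy-5-oxocyclopent-1-en-1-yl)amino]-7-oxohepta-1,3,5-trien-1-yl]-5-hydroxy-2-oxo-7-oxabicyclo[4.1.0]hept-3-en-3-yl]-8-methylnona-2,4,6-trienamide | CC(C)/C=C/C=C/C=C/C(=O)NC1=C[C@@](O)(/C=C(/C=C/C=C/C(=O)NC2=C(O)CCC2=O)[Si](C)(C)Cc2ccccc2)[C@@H]2O[C@@H]2C1=O
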